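**Plan**

- Retrosynthesis: cut the ester C–O bond (to angelic acid). Then cut C3–C4, C1–C2 and C1–C8a of the naphthalene ring that carries the side chain, giving an aryl(methoxy)carbene chromium complex (C4, C4a–C8a), one carbonyl ligand (C1) and a terminal alkyne (C2, C3). The alkyne goes back to 2,2-dimethylcyclobutanone.
- Enabling feature: ring A has oxygen at C1 and C4 (para), the cyclobutyl group at C2 and hydrogen at C3, and is fused to ring B with oxygen at C5 and C8. This is the pattern written by a carbene carbon, CO, a terminal alkyne and a 2,5-dioxygenated phenyl group.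
- Forward: ring B and the cyclobutane are bought. Ring A is the only ring made and is closed in the benzannulation. It is then oxidised to a quinone monoketal, the carbinol is esterified on this base-tolerant stage, and acid unveils quinone and phenols.
- Stereochemistry: the single stereocentre (R, quaternary carbinol) is set by Sharpless epoxidation of an E-allylic alcohol with D-(–)-diethyl tartrate and carried into the alkyne with its C–O bond intact. The Z ester geometry comes from angelic acid.

Key step: step 9

Remark: 5,8-dihydroxy-1,4-naphthoquinones equilibrate rapidly between their tautomers, so the product of the last step is the compound drawn whichever ring is written as the quinone.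

**Route**

Step 1
Reactants: 1 2-bromobenzene-1,4-diol
Product: 2 2-bromo-1,4-bis(methoxymethoxy)benzene
Conditions: MeOCH2Cl, i-Pr2NEt, CH2Cl2, 0 °C → rt
Reagents that add atoms: chloromethyl methyl ether, COCCl
Why: O-alkylation of both phenols (Williamson-type acetal ether formation) gives methoxymethyl ethers that survive organolithium, carbene and alkoxide chemistry, come off with acid at the end, and offer a hemilabile donor oxygen ortho to the future carbene carbon.

Step 2
Reactants: 2 2-bromo-1,4-bis(methoxymethoxy)benzene
Product: 5 pentacarbonyl{[2,5-bis(methoxymethoxy)phenyl](methoxy)methylidene}chromium, via aryllithium 3 (not isolated), via lithium acylchromate 4 (not isolated)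
Conditions: n-BuLi, THF, –78 °C; Cr(CO)6, –78 °C → rt; MeOTf, CH2Cl2, 0 °C
Reagents that add atoms: hexacarbonylchromium Cr(CO)6, O=C=[Cr](=C=O)(=C=O)(=C=O)(=C=O)=C=O; methyl trifluoromethanesulfonate, COS(=O)(=O)C(F)(F)F
Why: Fischer carbene synthesis, in which bromine–lithium exchange, addition of the aryllithium to a carbonyl ligand and O-methylation of the acyl chromate by a hard methylating agent give the aryl(methoxy)carbene complex.

Step 3
Reactants: 6 2,2-dimethylcyclobutan-1-one, 7 triethyl phosphonoacetate
Product: 8 ethyl (2E)-2-(2,2-dimethylcyclobutylidene)acetate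
Conditions: NaH, THF, 0 °C → reflux
Reagents that add atoms: none
Why: Horner–Wadsworth–Emmons olefination of the strained, electrophilic cyclobutanone should place the ester on the side of the ring CH2 and away from the gem-dimethyl group, so the E isomer should dominate, and any Z isomer (which would later give the wrong carbinol configuration) is removed by chromatography.

Step 4
Reactants: 8 ethyl (2E)-2-(2,2-dimethylcyclobutylidene)acetate
Product: 9 (2E)-2-(2,2-dimethylcyclobutylidene)ethan-1-ol
Conditions: i-Bu2AlH, CH2Cl2, –78 → 0 °C
Reagents that add atoms: none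
Why: 1,2-reduction of the conjugated ester to the allylic alcohol by the aluminium hydride leaves the exocyclic double bond and its geometry untouched.

Step 5
Reactants: 9 (2E)-2-(2,2-dimethylcyclobutylidene)ethan-1-ol
Product: 10 [(2R,3R)-4,4-dimethyl-1-oxaspiro[2.3]hexan-2-yl]methanol
Conditions: Ti(OiPr)4 (cat.), D-(–)-diethyl tartrate (cat.), t-BuOOH, 4 Å MS, CH2Cl2, –20 °C
Reagents that add atoms: tert-butyl hydroperoxide, CC(C)(C)OO
Why: Sharpless asymmetric epoxidation of an E-3,3-disubstituted allylic alcohol, in which the titanium tartrate binds the hydroxyl and delivers the peroxide oxygen to one alkene face, and with D-(–)-diethyl tartrate this is the face that makes both new centres R (the L-(+)-tartrate gives the 2S,3S series with alcohols of this type), so the quaternary spiro carbon is set under reagent control.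

Step 6
Reactants: 10 [(2R,3R)-4,4-dimethyl-1-oxaspiro[2.3]hexan-2-yl]methanol
Product: 11 (2S,3R)-2-(chloromethyl)-4,4-dimethyl-1-oxaspiro[2.3]hexane
Conditions: PPh3, CCl4, NaHCO3, reflux
Reagents that add atoms: tetrachloromethane, ClC(Cl)(Cl)Cl
Why: Appel chlorination replaces the primary hydroxyl by SN2 at the CH2 carbon without touching either epoxide C–O bond (the C2 descriptor changes only through CIP ranking), and the bicarbonate buffer protects the strained spiro epoxide from acid.

Step 7
Reactants: 11 (2S,3R)-2-(chloromethyl)-4,4-dimethyl-1-oxaspiro[2.3]hexane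
Product: 13 (1R)-1-ethynyl-2,2-dimethylcyclobutan-1-ol, via lithium chlorovinyl alkoxide 12 (not isolated)
Conditions: n-BuLi (3 equiv), THF, –78 → –30 °C; aq. NH4Cl
Reagents that add atoms: none
Why: base-induced double elimination of a 2,3-epoxy chloride to a propargylic alcohol (Takano–Yadav alkynol synthesis), in which deprotonation at CH2Cl opens the epoxide at its CH–O bond and the chlorovinyl alkoxide then loses HCl, so the tertiary C–O bond is never broken and the spiro configuration becomes the R carbinol unchanged.

Step 8
Reactants: 13 (1R)-1-ethynyl-2,2-dimethylcyclobutan-1-ol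
Product: 14 triethyl{[(1R)-1-ethynyl-2,2-dimethylcyclobutyl]oxy}silane
Conditions: Et3SiOTf, 2,6-lutidine, CH2Cl2, –78 → 0 °C
Reagents that add atoms: triethylsilyl trifluoromethanesulfonate, CC[Si](CC)(CC)OS(=O)(=O)C(F)(F)F
Why: silylation of the hindered tertiary alcohol with a silyl triflate masks the hydroxyl, which would otherwise trap the vinylketene intermediate of the benzannulation as a lactone.

Step 9
Reactants: 5 pentacarbonyl{[2,5-bis(methoxymethoxy)phenyl](methoxy)methylidene}chromium, 14 triethyl{[(1R)-1-ethynyl-2,2-dimethylcyclobutyl]oxy}silane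
Product: 16 2-[(1R)-2,2-dimethyl-1-(triethylsilyloxy)cyclobutyl]-4-methoxy-5,8-bis(methoxymethoxy)naphthalen-1-ol, via Cr(CO)3 naphthol complex 15 (not isolated)
Conditions: 14 (1.5 equiv), THF, 50 °C, Ar; then air, Et2O, rt
Reagents that add atoms: none
Why: Loss of one CO from 5 (eased by the ortho methoxymethoxy oxygen as a hemilabile donor) frees a site on zerovalent chromium for the alkyne, which inserts into the Cr=C bond with its CH end at the carbene carbon (C3–C4); CO insertion into the new vinylcarbene gives a chromium-bound vinylketene (C1–C2), and ring closure onto the free ortho carbon of the aryl group (C1–C8a) followed by tautomerisation gives the naphthol as its Cr(CO)3 complex 15, from which air releases 16. The closest known reaction type is the Dötz benzannulation of aryl(alkoxy)carbene chromium complexes with terminal alkynes, propargylic silyl ethers included. The one ring formed closes by a thermal six-electron electrocyclisation of the metal-bound dienylketene. No stereocentre is created, and the quaternary carbinol of 14 has no bond made or broken and no acidic hydrogen, so its R configuration is carried through. The step needs regioselective insertion, which the bulky quaternary propargylic carbon secures by staying away from the carbene carbon with its aryl and methoxy groups, so that it ends at C2 beside the CO-derived C1 with hydrogen at C3. It also needs a single annulation site and phenol formation, secured because the aryl ring has only one unsubstituted ortho carbon and because aryl(methoxy) chromium carbenes in THF favour CO insertion over indene or furan formation.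

Step 10
Reactants: 16 2-[(1R)-2,2-dimethyl-1-(triethylsilyloxy)cyclobutyl]-4-methoxy-5,8-bis(methoxymethoxy)naphthalen-1-ol
Product: 17 2-[(1R)-2,2-dimethyl-1-(triethylsilyloxy)cyclobutyl]-4,4-dimethoxy-5,8-bis(methoxymethoxy)naphthalen-1(4H)-one
Conditions: PhI(OAc)2, MeOH, 0 °C
Reagents that add atoms: methanol, CO
Why: oxidative dearomatisation of a para-methoxyphenol by the hypervalent iodine diacetate in methanol gives the quinone monoketal, because methanol attacks C4 (para to the phenol oxygen and already bearing OMe) and only ring A carries a free phenol, so the ring that is oxidised is fixed.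

Step 11
Reactants: 17 2-[(1R)-2,2-dimethyl-1-(triethylsilyloxy)cyclobutyl]-4,4-dimethoxy-5,8-bis(methoxymethoxy)naphthalen-1(4H)-one
Product: 18 2-[(1R)-1-hydroxy-2,2-dimethylcyclobutyl]-4,4-dimethoxy-5,8-bis(methoxymethoxy)naphthalen-1(4H)-one
Conditions: Bu4NF, AcOH, THF, 0 °C → rt
Reagents that add atoms: none
Why: fluoride-induced Si–O cleavage, buffered with acetic acid so that no free alkoxide persists, liberates the tertiary alcohol while ketal, methoxymethyl ethers and dienone stay intact.

Step 12
Reactants: 18 2-[(1R)-1-hydroxy-2,2-dimethylcyclobutyl]-4,4-dimethoxy-5,8-bis(methoxymethoxy)naphthalen-1(4H)-one, 19 angelic acid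
Product: 22 (1R)-1-[4,4-dimethoxy-5,8-bis(methoxymethoxy)-1-oxo-1,4-dihydronaphthalen-2-yl]-2,2-dimethylcyclobutyl (2Z)-2-methylbut-2-enoate, via mixed anhydride 20 (not isolated), via lithium alkoxide 21 (not isolated)
Conditions: 19, 2,4,6-Cl3C6H2COCl, Et3N, toluene, rt; 18, LiN(SiMe3)2, THF, –78 °C; combine, –78 → 0 °C
Reagents that add atoms: none
Why: Yamaguchi-type mixed-anhydride acylation of a preformed lithium alkoxide, in which the hindered alkoxide attacks the less shielded angeloyl carbonyl by addition–elimination without an acylium ion or a nucleophilic catalyst, so the Z geometry should be kept, and the substrate tolerates the base because the monoketal is no quinone and has no acidic hydrogen.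

Step 13
Reactants: 22 (1R)-1-[4,4-dimethoxy-5,8-bis(methoxymethoxy)-1-oxo-1,4-dihydronaphthalen-2-yl]-2,2-dimethylcyclobutyl (2Z)-2-methylbut-2-enoate
Product: 23 (1R)-1-(5,8-dihydroxy-1,4-dioxo-1,4-dihydronaphthalen-2-yl)-2,2-dimethylcyclobutyl (2Z)-2-methylbut-2-enoate
Conditions: CF3CO2H, H2O, CH2Cl2, 0 °C → rt
Reagents that add atoms: water, O
Why: acid hydrolysis of the dimethyl ketal to the C4 carbonyl and of both aryl methoxymethyl acetals in one operation unveils the naphthazarin, and the tertiary ester should survive because ionisation at a cyclobutyl carbon next to the electron-poor quinone is disfavoured.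

**Compound list**

1 | 2-bromobenzene-1,4-diol | Oc1ccc(O)c(Br)c1 | starting material
2 | 2-bromo-1,4-bis(methoxymethoxy)benzene | COCOc1ccc(OCOC)c(Br)c1 | intermediate
3 | [2,5-bis(methoxymethoxy)phenyl]lithium | [Li]c1cc(OCOC)ccc1OCOC | intermediate (not isolated)
4 | lithium pentacarbonyl{[2,5-bis(methoxymethoxy)phenyl](oxido)methylidene}chromate (acyl chromate) | [Li+].[O-]C(c1cc(OCOC)ccc1OCOC)=[Cr](=C=O)(=C=O)(=C=O)(=C=O)=C=O | intermediate (not isolated)
5 | pentacarbonyl{[2,5-bis(methoxymethoxy)phenyl](methoxy)methylidene}chromium | COC(c1cc(OCOC)ccc1OCOC)=[Cr](=C=O)(=C=O)(=C=O)(=C=O)=C=O | intermediate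
6 | 2,2-dimethylcyclobutan-1-one | CC1(C)CCC1=O | starting material
7 | triethyl phosphonoacetate | CCOC(=O)CP(=O)(OCC)OCC | starting material
8 | ethyl (2E)-2-(2,2-dimethylcyclobutylidene)acetate | CCOC(=O)/C=C1\CCC1(C)C | intermediate
9 | (2E)-2-(2,2-dimethylcyclobutylidene)ethan-1-ol | OC/C=C1\CCC1(C)C | intermediate
10 | [(2R,3R)-4,4-dimethyl-1-oxaspiro[2.3]hexan-2-yl]methanol | OC[C@H]1O[C@@]12CCC2(C)C | intermediate
11 | (2S,3R)-2-(chloromethyl)-4,4-dimethyl-1-oxaspiro[2.3]hexane | ClC[C@H]1O[C@@]12CCC2(C)C | intermediate
12 | lithium (1S)-1-(2-chloroethenyl)-2,2-dimethylcyclobutan-1-olate (same spatial arrangement as 13, descriptor S by CIP ranking, alkene geometry not defined) | [Li+].[O-][C@]1(C=CCl)CCC1(C)C | intermediate (not isolated)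
13 | (1R)-1-ethynyl-2,2-dimethylcyclobutan-1-ol | O[C@]1(C#C)CCC1(C)C | intermediate
14 | triethyl{[(1R)-1-ethynyl-2,2-dimethylcyclobutyl]oxy}silane | CC[Si](CC)(CC)O[C@]1(C#C)CCC1(C)C | intermediate
15 | tricarbonylchromium η6 complex of naphthol 16 (metal on the newly formed ring, written as two SMILES parts) | CC[Si](CC)(CC)O[C@]1(c2cc(OC)c3c(OCOC)ccc(OCOC)c3c2O)CCC1(C)C.O=C=[Cr](=C=O)=C=O | intermediate (not isolated)
16 | 2-[(1R)-2,2-dimethyl-1-(triethylsilyloxy)cyclobutyl]-4-methoxy-5,8-bis(methoxymethoxy)naphthalen-1-ol | CC[Si](CC)(CC)O[C@]1(c2cc(OC)c3c(OCOC)ccc(OCOC)c3c2O)CCC1(C)C | intermediate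
17 | 2-[(1R)-2,2-dimethyl-1-(triethylsilyloxy)cyclobutyl]-4,4-dimethoxy-5,8-bis(methoxymethoxy)naphthalen-1(4H)-one | CC[Si](CC)(CC)O[C@]1(C2=CC(OC)(OC)c3c(OCOC)ccc(OCOC)c3C2=O)CCC1(C)C | intermediate
18 | 2-[(1R)-1-hydroxy-2,2-dimethylcyclobutyl]-4,4-dimethoxy-5,8-bis(methoxymethoxy)naphthalen-1(4H)-one | O[C@]1(C2=CC(OC)(OC)c3c(OCOC)ccc(OCOC)c3C2=O)CCC1(C)C | intermediate
19 | angelic acid, (2Z)-2-methylbut-2-enoic acid | C/C=C(/C)C(=O)O | starting material
20 | (2Z)-2-methylbut-2-enoic 2,4,6-trichlorobenzoic anhydride | C/C=C(/C)C(=O)OC(=O)c1c(Cl)cc(Cl)cc1Cl | intermediate (not isolated)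
21 | lithium alkoxide of 18 | [Li+].[O-][C@]1(C2=CC(OC)(OC)c3c(OCOC)ccc(OCOC)c3C2=O)CCC1(C)C | intermediate (not isolated)
22 | (1R)-1-[4,4-dimethoxy-5,8-bis(methoxymethoxy)-1-oxo-1,4-dihydronaphthalen-2-yl]-2,2-dimethylcyclobutyl (2Z)-2-methylbut-2-enoate | C/C=C(/C)C(=O)O[C@]1(C2=CC(OC)(OC)c3c(OCOC)ccc(OCOC)c3C2=O)CCC1(C)C | intermediate
23 | (1R)-1-(5,8-dihydroxy-1,4-dioxo-1,4-dihydronaphthalen-2-yl)-2,2-dimethylcyclobutyl (2Z)-2-methylbut-2-enoate | C/C=C(/C)C(=O)O[C@]1(C2=CC(=O)c3c(O)ccc(O)c3C2=O)CCC1(C)C | target

**Count and risks**

Total steps: 13. Longest linear sequence: 11 steps (6 → 23, steps 3–8 and 9–13); the arene branch (steps 1–2) joins at step 9.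

Steps most likely to fail:

Step 9. The very hindered alkyne may insert so slowly at the temperature needed for CO loss that thermal decay of the carbene complex, or loss of silanol from the electron-rich naphthol on long heating, outruns ring formation. The fallback takes CO dissociation out of the annulation. It sets out from 5, which is warmed briefly in a non-coordinating solvent under an argon stream (or irradiated) to give the tetracarbonyl chelate tetracarbonyl{[2,5-bis(methoxymethoxy)phenyl](methoxy)methylidene-κC,κO}chromium F1, in which the ortho methoxymethoxy oxygen fills the vacated site. Such hemilabile chelates open at or below room temperature, so F1 and 14 are combined in THF at room temperature, and air work-up as before brings the sequence back to 16.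

Step 12. Acyl transfer to the crowded tertiary alkoxide may remain incomplete, and longer reaction times invite geometric isomerisation of the Z acyl donor. The fallback makes the ester bond first and the Z alkene afterwards. It sets out from 18, whose lithium alkoxide is acylated with the small, saturated 2-[bis(2,2,2-trifluoroethoxy)phosphoryl]propanoyl chloride to give the phosphonopropionate ester (1R)-1-[4,4-dimethoxy-5,8-bis(methoxymethoxy)-1-oxo-1,4-dihydronaphthalen-2-yl]-2,2-dimethylcyclobutyl 2-[bis(2,2,2-trifluoroethoxy)phosphoryl]propanoate F2. A Still–Gennari olefination of F2 with acetaldehyde (KN(SiMe3)2, 18-crown-6, THF, –78 °C) should then give the Z-trisubstituted enoate and so return to 22.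

Step 5. Enantioface discrimination may be insufficient for this alkylidenecyclobutane, or the strained oxaspirohexane may be opened or ring-expanded by the Lewis-acidic titanium medium. The fallback makes the carbinol racemic and resolves it. It sets out from 6, which with HC≡CMgBr in THF gives racemic 1-ethynyl-2,2-dimethylcyclobutan-1-ol F3. The lithium alkoxide of F3 (n-BuLi, 1 equiv) adds to (R)-1-(naphthalen-1-yl)ethyl isocyanate, and the two diastereomeric carbamates are separated by chromatography or crystallisation. The diastereomer with the R carbinol, (1R)-1-ethynyl-2,2-dimethylcyclobutyl N-[(1R)-1-(naphthalen-1-yl)ethyl]carbamate F4, is identified by X-ray analysis against the known auxiliary centre and cleaved with HSiCl3/Et3N, which returns to 13.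

**Further compounds**

F1 | step 9 | tetracarbonyl{[2,5-bis(methoxymethoxy)phenyl](methoxy)methylidene-κC,κO}chromium (chelate through the ortho ether oxygen) | COC1=[Cr-](=C=O)(=C=O)(=C=O)(=C=O)[O+](COC)c2ccc(OCOC)cc21
F2 | step 12 | (1R)-1-[4,4-dimethoxy-5,8-bis(methoxymethoxy)-1-oxo-1,4-dihydronaphthalen-2-yl]-2,2-dimethylcyclobutyl 2-[bis(2,2,2-trifluoroethoxy)phosphoryl]propanoate (both epimers at the phosphonate-bearing carbon) | CC(C(=O)O[C@]1(C2=CC(OC)(OC)c3c(OCOC)ccc(OCOC)c3C2=O)CCC1(C)C)P(=O)(OCC(F)(F)F)OCC(F)(F)F
F3 | step 5 | racemic 1-ethynyl-2,2-dimethylcyclobutan-1-ol | OC1(C#C)CCC1(C)C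
F4 | step 5 | (1R)-1-ethynyl-2,2-dimethylcyclobutyl N-[(1R)-1-(naphthalen-1-yl)ethyl]carbamate | C[C@@H](NC(=O)O[C@]1(C#C)CCC1(C)C)c1cccc2ccccc12
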